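**Plan**

- Ring positions follow the cyclohexenone: C1 carbonyl, C2 (bears CH2O), C3 (vinylic CH), C4 (ester carbon), C5 (isopropyl carbon), C6 (carbinol carbon). Tig = tigloyl = (2E)-2-methylbut-2-enoyl.
- Retrosynthesis: cut the C6–OH bond first (late alpha'-hydroxylation), then both tiglate C–O bonds (the one at C4 with inversion), then the C4–O bond (gamma-oxygenation). Finally cut the ring bonds C1–C2 and C3–C4, which removes C2/C3 as a C-silylated propargyl ether and leaves C4–C5–C6–C1 as 3-isopropylcyclobutanone.
- Enabling feature: once the C2=C3 unit is taken out of the six-membered ring, C1 and the isopropyl-bearing C5 lie on a mirror plane of a strained four-membered ketone, whose two C(=O)–CH2 bonds are therefore enantiotopic.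
- Forward: the four-membered ring arises by dichloroketene [2+2] cycloaddition and dechlorination; the six-membered ring by nickel-catalysed insertion of the alkyne into one C(=O)–CH2 bond (ring expansion), a C-silyl group fixing the alkyne orientation. Then follow C3 desilylation, C4 oxygenation, double esterification and C6 hydroxylation.
- Stereochemistry: C5 from ligand-controlled choice between the two enantiotopic ring bonds; C4 from oxidation anti to isopropyl followed by Mitsunobu inversion; C6 from oxidation anti to the isopropyl and C4 ester groups.

Key step: step 4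

Remark: the sense of asymmetric induction in step 4 cannot be predicted with confidence, so the ligand antipode that delivers (5R)-8 is to be established on the first run.

**Step 1**
Reactants: 1 3-methylbut-1-ene (excess); 2 trichloroacetyl chloride
Product: 4 racemic 2,2-dichloro-3-isopropylcyclobutan-1-one, via dichloroketene 3 (not isolated)
Conditions: zinc–copper couple, Et2O/DME, 0 °C to rt, slow addition of 2
Reagents that add atoms: none
Why: Zinc dechlorinates 2 to dichloroketene, which should add to the terminal alkene in a thermal ketene–alkene [2+2] cycloaddition with the carbonyl carbon bonding to the CH2 terminus, so that the isopropyl group sits at C3; the single stereocentre forms as a racemate and loses its stereogenicity in step 2.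

**Step 2**
Reactants: 4 racemic 2,2-dichloro-3-isopropylcyclobutan-1-one
Product: 5 3-isopropylcyclobutan-1-one
Conditions: Zn dust, AcOH, rt to 60 °C
Reagents that add atoms: none
Why: Zinc in acetic acid reduces both alpha C–Cl bonds of the alpha,alpha-dichloroketone (reductive dehalogenation) without opening the strained ring, giving the achiral, mirror-symmetric ketone.

**Step 3**
Reactants: 6 3-(trimethylsilyl)prop-2-yn-1-ol
Product: 7 tert-butyldimethyl{[3-(trimethylsilyl)prop-2-yn-1-yl]oxy}silane
Conditions: TBSCl, imidazole, CH2Cl2, 0 °C to rt
Reagents that add atoms: tert-butyldimethylsilyl chloride (TBSCl), CC(C)(C)[Si](C)(C)Cl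
Why: Standard silyl ether formation masks the propargylic hydroxyl, which would otherwise protonate organonickel intermediates in step 4, while the C-silyl group is untouched under these mild conditions.

**Step 4**
Reactants: 5 3-isopropylcyclobutan-1-one; 7 tert-butyldimethyl{[3-(trimethylsilyl)prop-2-yn-1-yl]oxy}silane
Product: 8 (5R)-2-{[(tert-butyldimethylsilyl)oxy]methyl}-5-isopropyl-3-(trimethylsilyl)cyclohex-2-en-1-one
Conditions: Ni(cod)2 (10 mol%), BINOL-derived bis(1-phenylethyl)phosphoramidite ligand (20 mol%; all-like diastereomer, as the enantiomer selected for (5R)-8), toluene, 90 °C, slow addition of 7 (1.5 equiv)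
Reagents that add atoms: none
Why: Proposed new method: oxidative cyclization of the ketone carbonyl and the alkyne on zerovalent nickel should give a spiro oxanickelacyclopentene in which, for steric reasons and because silicon stabilises the adjacent C–Ni bond, the silyl-bearing carbon is bound to nickel and the CH2OTBS-bearing carbon to the former carbonyl carbon; strain-driven beta-carbon elimination of one ring C–C bond then gives a seven-membered nickelacycle, and C(sp2)–C(sp3) reductive elimination releases the cyclohexenone with both new bonds (C1–C2 and C3–C4) made in one catalytic cycle. The closest known reaction type is the nickel-catalysed intermolecular insertion of internal alkynes into 3-substituted cyclobutanones and azetidin-3-ones with achiral phosphines, together with the enantioselective intramolecular alkene insertion into cyclobutanones on zerovalent nickel with a chiral phosphoramidite; what is new is the enantioselective intermolecular version. The six-membered ring is closed not by an exo or endo cyclisation but by ring expansion, that is reductive elimination from the nickelacycloheptenone (formal [4+2] of a C–C sigma bond with the alkyne). The only stereocentre, C5, becomes stereogenic when the chiral ligand on nickel selects one of the two enantiotopic C(=O)–CH2 bonds in the beta-carbon elimination, so the ligand is the controlling element. The step needs enantiotopic-bond selectivity (ligand), one alkyne orientation (secured by the C-silyl group, which ends at C3) and chemoselectivity over alkyne oligomerisation (secured by the bulky silylalkyne and its slow addition).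

**Step 5**
Reactants: 8 (5R)-2-{[(tert-butyldimethylsilyl)oxy]methyl}-5-isopropyl-3-(trimethylsilyl)cyclohex-2-en-1-one
Product: 9 (5S)-2-(hydroxymethyl)-5-isopropylcyclohex-2-en-1-one
Conditions: TBAF·3H2O (3 equiv), THF, 0 °C to 40 °C
Reagents that add atoms: none
Why: Fluoride cleaves the primary O–Si bond and, by attack at the vinylic silicon with protonation of carbon by water, should also cleave the C3–Si bond of the beta-silyl enone (fluoride-mediated desilylation and protodesilylation), so the orientation-fixing helper and the oxygen protecting group leave together; C5 is not involved and its descriptor changes only because the priorities change.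

**Step 6**
Reactants: 9 (5S)-2-(hydroxymethyl)-5-isopropylcyclohex-2-en-1-one
Product: 11 (4S,5S)-4-hydroxy-2-(hydroxymethyl)-5-isopropylcyclohex-2-en-1-one, via bis(trimethylsilyl) dienol ether 10 (not isolated)
Conditions: MeMgBr (2.3 equiv), FeCl3 (5 mol%), Et2O, −20 °C; TMSCl, Et3N, DMPU, −20 °C to rt; pentane filtration; DMDO, acetone/CH2Cl2, −78 to −40 °C; citric acid, MeOH, 0 °C
Reagents that add atoms: dimethyldioxirane (DMDO), CC1(C)OO1; chlorotrimethylsilane (TMSCl), C[Si](C)(C)Cl (silyl groups carried only in 10)
Why: Iron-catalysed deprotonation by MeMgBr should give, after the hydroxyl proton is consumed, the through-conjugated C1–C4 magnesium dienolate (thermodynamic gamma-deprotonation, the C7 alkoxide being too poor a leaving group to be expelled), which is O-silylated; DMDO then epoxidises the terminal C3=C4 bond from the face opposite the adjacent C5 isopropyl group, and silyl-assisted opening (vinylogous Rubottom oxidation) with acidic methanolysis gives the 4-hydroxy enone with the new C4 hydroxyl trans to isopropyl (substrate control).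

**Step 7**
Reactants: 11 (4S,5S)-4-hydroxy-2-(hydroxymethyl)-5-isopropylcyclohex-2-en-1-one; 12 tiglic acid (3 equiv)
Product: 13 (4R,5S)-5-isopropyl-4-(tigloyloxy)-2-[(tigloyloxy)methyl]cyclohex-2-en-1-one
Conditions: PPh3 (3 equiv), DIAD (3 equiv), toluene, 0 °C to rt
Reagents that add atoms: none
Why: Under Mitsunobu conditions the primary allylic alcohol is esterified without stereochemical consequence and the secondary allylic C4 alcohol is displaced by tiglate in an SN2 process with inversion (as known for menthol-type alcohols next to an isopropyl-bearing carbon), which turns the trans alcohol into the required cis C4 ester.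

**Step 8**
Reactants: 13 (4R,5S)-5-isopropyl-4-(tigloyloxy)-2-[(tigloyloxy)methyl]cyclohex-2-en-1-one
Product: 15 (4S,5R,6R)-6-hydroxy-5-isopropyl-4-(tigloyloxy)-2-[(tigloyloxy)methyl]cyclohex-2-en-1-one, via trimethylsilyl dienol ether 14 (not isolated)
Conditions: TMSOTf, Et3N, CH2Cl2, −78 to 0 °C; pentane filtration; DMDO, acetone/CH2Cl2, −78 °C; citric acid, THF/H2O, 0 °C
Reagents that add atoms: dimethyldioxirane (DMDO), CC1(C)OO1; trimethylsilyl trifluoromethanesulfonate (TMSOTf), C[Si](C)(C)OS(=O)(=O)C(F)(F)F (silyl group carried only in 14)
Why: Soft enolisation of the enone should give the kinetic cross-conjugated 2-silyloxy diene by deprotonation at C6, whose electron-rich enol ether bond is epoxidised by DMDO from the face opposite both the C5 isopropyl and the C4 tigloyloxy groups, and hydrolysis then gives the C6 hydroxy ketone trans to isopropyl (Rubottom oxidation), the electron-poor enone and tiglate double bonds being left alone.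

**Compound list**

1 | 3-methylbut-1-ene | C=CC(C)C | starting material
2 | trichloroacetyl chloride | ClC(=O)C(Cl)(Cl)Cl | starting material
3 | dichloroketene | ClC(Cl)=C=O | intermediate
4 | racemic 2,2-dichloro-3-isopropylcyclobutan-1-one | CC(C)C1CC(=O)C1(Cl)Cl | intermediate
5 | 3-isopropylcyclobutan-1-one | CC(C)C1CC(=O)C1 | intermediate
6 | 3-(trimethylsilyl)prop-2-yn-1-ol | C[Si](C)(C)C#CCO | starting material
7 | tert-butyldimethyl{[3-(trimethylsilyl)prop-2-yn-1-yl]oxy}silane | C[Si](C)(C)C#CCO[Si](C)(C)C(C)(C)C | intermediate
8 | (5R)-2-{[(tert-butyldimethylsilyl)oxy]methyl}-5-isopropyl-3-(trimethylsilyl)cyclohex-2-en-1-one | O=C1C(CO[Si](C)(C)C(C)(C)C)=C([Si](C)(C)C)C[C@H](C(C)C)C1 | intermediate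
9 | (5S)-2-(hydroxymethyl)-5-isopropylcyclohex-2-en-1-one | O=C1C(CO)=CC[C@H](C(C)C)C1 | intermediate
10 | (5S)-5-isopropyl-1-(trimethylsilyloxy)-2-[(trimethylsilyloxy)methyl]cyclohexa-1,3-diene | C[Si](C)(C)OCC1=C(O[Si](C)(C)C)C[C@@H](C(C)C)C=C1 | intermediate
11 | (4S,5S)-4-hydroxy-2-(hydroxymethyl)-5-isopropylcyclohex-2-en-1-one (hydroxyl trans to isopropyl) | O=C1C(CO)=C[C@@H](O)[C@H](C(C)C)C1 | intermediate
12 | tiglic acid, (2E)-2-methylbut-2-enoic acid | C/C=C(\C)C(=O)O | starting material
13 | (4R,5S)-5-isopropyl-4-(tigloyloxy)-2-[(tigloyloxy)methyl]cyclohex-2-en-1-one (C4 ester cis to isopropyl) | C/C=C(\C)C(=O)OCC1=C[C@H](OC(=O)/C(C)=C/C)[C@H](C(C)C)CC1=O | intermediate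
14 | [(3R,4R)-4-isopropyl-3-(tigloyloxy)-6-(trimethylsilyloxy)cyclohexa-1,5-dien-1-yl]methyl tiglate | C/C=C(\C)C(=O)OCC1=C[C@H](OC(=O)/C(C)=C/C)[C@H](C(C)C)C=C1O[Si](C)(C)C | intermediate
15 | (4S,5R,6R)-6-hydroxy-5-isopropyl-4-(tigloyloxy)-2-[(tigloyloxy)methyl]cyclohex-2-en-1-one | C/C=C(\C)C(=O)OCC1=C[C@H](OC(=O)/C(C)=C/C)[C@H](C(C)C)[C@@H](O)C1=O | target

**Step count and risks**

Total step count: 8. Longest linear sequence: 7 steps (steps 1, 2, 4, 5, 6, 7, 8 from 1 and 2 to 15); the alkyne branch is one step (step 3).

The three steps most likely to fail:

1. Step 4 (the step beyond precedent). The chiral ligand may differentiate the two enantiotopic C(=O)–CH2 bonds poorly, or the phosphoramidite–nickel catalyst may not turn over with the hindered silylalkyne, so that alkyne oligomerisation takes over. Fallback, using known chemistry: from 5 and 7 the insertion is run with the established achiral system Ni(cod)2/PCy3 in toluene at 100 °C to give racemic 2-{[(tert-butyldimethylsilyl)oxy]methyl}-5-isopropyl-3-(trimethylsilyl)cyclohex-2-en-1-one F1. This is resolved by preparative chromatography on a chiral stationary phase; the (5R) enantiomer is 8, where the route is rejoined.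

2. Step 6. Deprotonation may occur at C6 instead of C4, the epoxidation may take place at the enol ether bond C1=C2 instead of C3=C4, or the C7 oxygen may be lost from the dienolate with aromatisation to a phenol. Fallback: from 9, acylation with tigloyl chloride (pyridine, DMAP, CH2Cl2) gives [(4S)-4-isopropyl-6-oxocyclohex-1-en-1-yl]methyl tiglate F2. Wohl–Ziegler bromination at the gamma position (N-bromosuccinimide, AIBN, PhCF3, reflux) should place bromine anti to isopropyl and give [(3S,4S)-3-bromo-4-isopropyl-6-oxocyclohex-1-en-1-yl]methyl tiglate F3. Displacement with cesium tiglate F4 (made from 12 and Cs2CO3) in DMF at rt proceeds with inversion and comes back to the route at 13, so that step 7 is bypassed as well.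

3. Step 7. Substitution at the hindered C4 position by the weakly acidic tiglic acid may be slow, so that elimination towards a dienone and its aromatisation, or esterification with retention, compete. Fallback: from 11, selective acylation of the primary hydroxyl (tigloyl chloride, 2,4,6-collidine, CH2Cl2, −78 °C) gives [(3S,4S)-3-hydroxy-4-isopropyl-6-oxocyclohex-1-en-1-yl]methyl tiglate F5. Mesylation (MsCl, Et3N, CH2Cl2, −20 °C) gives [(3S,4S)-4-isopropyl-3-(methanesulfonyloxy)-6-oxocyclohex-1-en-1-yl]methyl tiglate F6. Displacement with cesium tiglate F4 (18-crown-6, toluene, 40 °C) with inversion returns to the route at 13.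

**Further compounds**

F1 | step 4 | racemic 2-{[(tert-butyldimethylsilyl)oxy]methyl}-5-isopropyl-3-(trimethylsilyl)cyclohex-2-en-1-one | CC(C)C1CC(=O)C(CO[Si](C)(C)C(C)(C)C)=C([Si](C)(C)C)C1
F2 | step 6 | [(4S)-4-isopropyl-6-oxocyclohex-1-en-1-yl]methyl tiglate | C/C=C(\C)C(=O)OCC1=CC[C@H](C(C)C)CC1=O
F3 | step 6 | [(3S,4S)-3-bromo-4-isopropyl-6-oxocyclohex-1-en-1-yl]methyl tiglate | C/C=C(\C)C(=O)OCC1=C[C@@H](Br)[C@H](C(C)C)CC1=O
F4 | step 6 | cesium tiglate | C/C=C(\C)C(=O)[O-].[Cs+]
F5 | step 7 | [(3S,4S)-3-hydroxy-4-isopropyl-6-oxocyclohex-1-en-1-yl]methyl tiglate | C/C=C(\C)C(=O)OCC1=C[C@@H](O)[C@H](C(C)C)CC1=O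
F6 | step 7 | [(3S,4S)-4-isopropyl-3-(methanesulfonyloxy)-6-oxocyclohex-1-en-1-yl]methyl tiglate | C/C=C(\C)C(=O)OCC1=C[C@@H](OS(C)(=O)=O)[C@H](C(C)C)CC1=O
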